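**Retrosynthetic overview**

1. Ring B comes from the arene methyl 4‑hydroxybenzoate 1, hydrogenated to the achiral keto ester 2. The key step is an enantioselective α‑bromination that tells apart the two mirror‑related α‑CH2 groups of 2 (kinetic trans 3, equilibrated to cis 4).
2. MeMgBr on 4 sets the cis‑bromohydrin (5). The ester carbon then becomes the linking C(=CH2) through carbinol 6, allylsilane 7 and allyl bromide 8.
3. Ring A is taken intact from (S)‑carvone 9: epoxide 10 (sets the tertiary C–O), diol 11, α‑ketol 12.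
4. The CH2–ring A bond is made by allylation of dianion 13 with 8 (gives 14). The last disconnection is the secondary carbinol of ring A, from ketone 14 to target 15.
5. Ring order: ring B is released first from the benzene ring, ring A arrives preformed; no ring is closed in the route.

In step 2 the enantiomer of the catalyst is chosen to give the (1R) series.

**Step 1**
Reactants: 1 methyl 4‑hydroxybenzoate
Product: 2 methyl 4‑oxocyclohexane‑1‑carboxylate
Conditions: H2 (10 bar), 5 wt% Pd on carbon, AlCl3 (10 mol%), CH2Cl2, 50 °C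
Reagents that add atoms: none
Why: Partial hydrogenation of a phenol (dearomatization) stops at the cyclohexanone because the Lewis‑acid‑bound ketone is not reduced further on palladium metal; the product has a mirror plane through C1 and C4, so no stereocentre is set.

**Step 2**
Reactants: 2 methyl 4‑oxocyclohexane‑1‑carboxylate
Product: 4 methyl (1R,3R)‑3‑bromo‑4‑oxocyclohexane‑1‑carboxylate, via trans-bromoketone 3 (not isolated)
Conditions: trans‑4,5‑diphenylimidazolidine (20 mol%, whichever enantiomer delivers the (1R) product), PhCO2H (20 mol%), 4,4‑dibromo‑2,6‑di‑tert‑butylcyclohexa‑2,5‑dien‑1‑one (1.05 equiv), THF, −30 °C; then LiBr (0.2 equiv), DMF, 23 °C; chromatography, recovered 3 re‑equilibrated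
Reagents that add atoms: 4,4‑dibromo‑2,6‑di‑tert‑butylcyclohexa‑2,5‑dien‑1‑one, CC(C)(C)C1=CC(Br)(Br)C=C(C(C)(C)C)C1=O; lithium bromide (exchanges bromine with the product), [Li+].[Br-]
Why: Proposed new method: the chiral secondary amine forms one of the two enantiotopic enamines of 2, which is brominated axially by the mild Br+ donor, so the choice of α‑carbon fixes C1 as R; the labile C–Br centre is then equilibrated by bromide SN2 exchange towards the diequatorial cis isomer (3R), expected to be favoured only about 2:1 in polar medium, without loss of enantiopurity because C1 is not touched; the closest known reactions are the imidazolidine‑catalysed enantioselective α‑bromination and α‑chlorination of cyclohexanone and the enamine‑catalysed desymmetrization of 4‑substituted cyclohexanones by α‑aminoxylation or α‑fluorination.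

**Step 3**
Reactants: 4 methyl (1R,3R)‑3‑bromo‑4‑oxocyclohexane‑1‑carboxylate
Product: 7 (1S,2R,4R)‑2‑bromo‑1‑methyl‑4‑[3‑(trimethylsilyl)prop‑1‑en‑2‑yl]cyclohexan‑1‑ol, via hydroxy ester 5 (not isolated), via bis-silyl carbinol 6 (not isolated)
Conditions: MeMgBr (1.05 equiv), Et2O, −78 °C; then transfer into Me3SiCH2MgCl (4 equiv), CeCl3 (4 equiv), THF, −78 → 0 °C; then 1 M HCl, 23 °C
Reagents that add atoms: methylmagnesium bromide, C[Mg]Br; (trimethylsilyl)methylmagnesium chloride, C[Si](C)(C)C[Mg]Cl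
Why: Chemoselective Grignard addition to the activated α‑bromoketone from the equatorial direction, trans to the equatorial bromine (as in the classical formation of cis‑halohydrins from 2‑halocyclohexanones), sets the tertiary carbinol as S with OH axial and cis to Br; double addition of the silylmethyl cerium reagent to the ester followed by acid‑induced Peterson elimination then turns the ester carbon into the 2‑substituted allylsilane.

**Step 4**
Reactants: 7 (1S,2R,4R)‑2‑bromo‑1‑methyl‑4‑[3‑(trimethylsilyl)prop‑1‑en‑2‑yl]cyclohexan‑1‑ol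
Product: 8 (1S,2R,4R)‑2‑bromo‑4‑(3‑bromoprop‑1‑en‑2‑yl)‑1‑methylcyclohexan‑1‑ol
Conditions: NBS (1.05 equiv), CH2Cl2, −78 °C
Reagents that add atoms: N‑bromosuccinimide, O=C1CCC(=O)N1Br
Why: Electrophilic bromodesilylation of an allylsilane (SE2'): Br+ adds to the terminal CH2, the β‑silyl cation loses silicon and the 1,1‑disubstituted alkene is regenerated regiospecifically, with no stereocentre involved.

**Step 5**
Reactants: 9 (S)‑(+)‑carvone, (5S)‑2‑methyl‑5‑(prop‑1‑en‑2‑yl)cyclohex‑2‑en‑1‑one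
Product: 10 (1S,4S,6S)‑1‑methyl‑4‑(prop‑1‑en‑2‑yl)‑7‑oxabicyclo[4.1.0]heptan‑2‑one
Conditions: 30% H2O2, NaOH (cat.), MeOH, 0 °C
Reagents that add atoms: hydrogen peroxide, OO
Why: Weitz–Scheffer nucleophilic epoxidation: hydroperoxide adds axially to the β‑carbon anti to the equatorial isopropenyl group, so the epoxide oxygen (the future tertiary C–O bond) is trans to isopropenyl.

**Step 6**
Reactants: 10 (1S,4S,6S)‑1‑methyl‑4‑(prop‑1‑en‑2‑yl)‑7‑oxabicyclo[4.1.0]heptan‑2‑one
Product: 11 (1S,2R,4S)‑1‑methyl‑4‑(prop‑1‑en‑2‑yl)cyclohexane‑1,2‑diol (major C2 epimer; the minor epimer is carried along)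
Conditions: LiEt3BH (3 equiv), THF, −78 → 40 °C; aq NaOH work‑up
Reagents that add atoms: none
Why: Hydride reduction of the ketone followed by SN2 epoxide opening at the secondary carbon, the only site the bulky triethylborohydride can reach, keeps the tertiary C–O bond with its configuration (1S); the secondary carbinol (mainly R, hydride anti to the epoxide oxygen) is removed in the next step.

**Step 7**
Reactants: 11 (1S,2R,4S)‑1‑methyl‑4‑(prop‑1‑en‑2‑yl)cyclohexane‑1,2‑diol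
Product: 12 (2S,5S)‑2‑hydroxy‑2‑methyl‑5‑(prop‑1‑en‑2‑yl)cyclohexan‑1‑one
Conditions: IBX (1.5 equiv), EtOAc, 75 °C
Reagents that add atoms: none
Why: Hypervalent‑iodine oxidation of the secondary alcohol of a 1,2‑diol gives the α‑ketol without C–C cleavage; both C2 epimers converge and no stereocentre is created.

**Step 8**
Reactants: 12 (2S,5S)‑2‑hydroxy‑2‑methyl‑5‑(prop‑1‑en‑2‑yl)cyclohexan‑1‑one; 8 (1S,2R,4R)‑2‑bromo‑4‑(3‑bromoprop‑1‑en‑2‑yl)‑1‑methylcyclohexan‑1‑ol
Product: 14 (2S,5S,6R)‑6‑{2‑[(1R,3R,4S)‑3‑bromo‑4‑hydroxy‑4‑methylcyclohexyl]prop‑2‑en‑1‑yl}‑2‑hydroxy‑2‑methyl‑5‑(prop‑1‑en‑2‑yl)cyclohexan‑1‑one, via dilithium enolate 13 (not isolated)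
Conditions: 12 (1.5 equiv), LiN(i‑Pr)2 (4.0 equiv), THF, −78 → 0 °C; DMPU, then 8 (1.0 equiv), −78 → −20 °C; AcOH
Reagents that add atoms: none
Why: SN2 C‑allylation of the only possible enolate of the ketol (the other α‑carbon is quaternary) occurs anti to the adjacent isopropenyl group, setting C6 as R (trans); this is also the thermodynamic epimer, and any minor enantiomer of 8 becomes a separable diastereomer here.

**Step 9**
Reactants: 14 (2S,5S,6R)‑6‑{2‑[(1R,3R,4S)‑3‑bromo‑4‑hydroxy‑4‑methylcyclohexyl]prop‑2‑en‑1‑yl}‑2‑hydroxy‑2‑methyl‑5‑(prop‑1‑en‑2‑yl)cyclohexan‑1‑one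
Product: 15 (1S,2S,3R,4S)‑3‑{2‑[(1R,3R,4S)‑3‑bromo‑4‑hydroxy‑4‑methylcyclohexyl]prop‑2‑en‑1‑yl}‑1‑methyl‑4‑(prop‑1‑en‑2‑yl)cyclohexane‑1,2‑diol
Conditions: NaBH4, MeOH, −40 → 0 °C
Reagents that add atoms: none
Why: Axial hydride delivery to the cyclohexanone, whose other face is shielded by the axial methyl of the neighbouring carbinol carbon, gives the equatorial alcohol (2S) trans to both flanking substituents, and borohydride leaves the secondary bromide and both alkenes untouched.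

**Compound list**

1 | methyl 4‑hydroxybenzoate | COC(=O)c1ccc(O)cc1 | starting material
2 | methyl 4‑oxocyclohexane‑1‑carboxylate | COC(=O)C1CCC(=O)CC1 | intermediate
3 | methyl (1R,3S)‑3‑bromo‑4‑oxocyclohexane‑1‑carboxylate (trans, Br axial) | COC(=O)[C@@H]1CCC(=O)[C@@H](Br)C1 | intermediate
4 | methyl (1R,3R)‑3‑bromo‑4‑oxocyclohexane‑1‑carboxylate (cis, diequatorial) | COC(=O)[C@@H]1CCC(=O)[C@H](Br)C1 | intermediate
5 | methyl (1R,3R,4S)‑3‑bromo‑4‑hydroxy‑4‑methylcyclohexane‑1‑carboxylate (formed as its bromomagnesium alkoxide) | COC(=O)[C@@H]1CC[C@](C)(O)[C@H](Br)C1 | intermediate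
6 | 2‑[(1R,3R,4S)‑3‑bromo‑4‑hydroxy‑4‑methylcyclohexyl]‑1,3‑bis(trimethylsilyl)propan‑2‑ol | C[Si](C)(C)CC(O)(C[Si](C)(C)C)[C@@H]1CC[C@](C)(O)[C@H](Br)C1 | intermediate
7 | (1S,2R,4R)‑2‑bromo‑1‑methyl‑4‑[3‑(trimethylsilyl)prop‑1‑en‑2‑yl]cyclohexan‑1‑ol | C=C(C[Si](C)(C)C)[C@@H]1CC[C@](C)(O)[C@H](Br)C1 | intermediate
8 | (1S,2R,4R)‑2‑bromo‑4‑(3‑bromoprop‑1‑en‑2‑yl)‑1‑methylcyclohexan‑1‑ol | C=C(CBr)[C@@H]1CC[C@](C)(O)[C@H](Br)C1 | intermediate
9 | (S)‑(+)‑carvone, (5S)‑2‑methyl‑5‑(prop‑1‑en‑2‑yl)cyclohex‑2‑en‑1‑one | CC1=CC[C@@H](CC1=O)C(C)=C | starting material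
10 | (1S,4S,6S)‑1‑methyl‑4‑(prop‑1‑en‑2‑yl)‑7‑oxabicyclo[4.1.0]heptan‑2‑one (epoxide trans to isopropenyl) | O=C1C[C@@H](C(C)=C)C[C@@H]2O[C@]12C | intermediate
11 | (1S,2R,4S)‑1‑methyl‑4‑(prop‑1‑en‑2‑yl)cyclohexane‑1,2‑diol (major C2 epimer) | CC(=C)[C@H]1CC[C@](C)(O)[C@H](O)C1 | intermediate
12 | (2S,5S)‑2‑hydroxy‑2‑methyl‑5‑(prop‑1‑en‑2‑yl)cyclohexan‑1‑one (OH trans to isopropenyl) | CC(=C)[C@H]1CC[C@](C)(O)C(=O)C1 | intermediate
13 | dilithium (3S,6S)‑6‑methyl‑3‑(prop‑1‑en‑2‑yl)cyclohex‑1‑ene‑1,6‑bis(olate) | [Li+].[Li+].CC(=C)[C@H]1CC[C@](C)([O-])C([O-])=C1 | intermediate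
14 | (2S,5S,6R)‑6‑{2‑[(1R,3R,4S)‑3‑bromo‑4‑hydroxy‑4‑methylcyclohexyl]prop‑2‑en‑1‑yl}‑2‑hydroxy‑2‑methyl‑5‑(prop‑1‑en‑2‑yl)cyclohexan‑1‑one | C=C(C[C@@H]1[C@@H](C(=C)C)CC[C@](C)(O)C1=O)[C@@H]1CC[C@](C)(O)[C@H](Br)C1 | intermediate
15 | (1S,2S,3R,4S)‑3‑{2‑[(1R,3R,4S)‑3‑bromo‑4‑hydroxy‑4‑methylcyclohexyl]prop‑2‑en‑1‑yl}‑1‑methyl‑4‑(prop‑1‑en‑2‑yl)cyclohexane‑1,2‑diol | C=C(C[C@@H]1[C@@H](C(=C)C)CC[C@](C)(O)[C@H]1O)[C@@H]1CC[C@](C)(O)[C@H](Br)C1 | target

**Step count**

Total step count: 9. Longest linear sequence: 6 steps (steps 1, 2, 3, 4, 8, 9).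

**Steps most likely to fail, with fallbacks**

Step 2 is the least secure. The desymmetrizing variant of the enamine bromination is unproven, its level of induction is assumed, and the cis:trans equilibrium of the bromoketone is only modestly in favour of 4. The fallback sets out from 2 and breaks the symmetry by deprotonation instead of by C–Br bond formation. The lithium amide of (S,S)‑bis(1‑phenylethyl)amine is used; I recall its antipode giving the (S)‑enol silane from 4‑tert‑butylcyclohexanone, but the sense should be confirmed. With in‑situ Me3SiCl in THF at −78 °C it removes one of the enantiotopic axial α‑protons and gives methyl (1R)‑4‑[(trimethylsilyl)oxy]cyclohex‑3‑ene‑1‑carboxylate F1. NBS brominates F1 axially to 3, and the LiBr equilibration of step 2 brings the route back to 4.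

Step 3 is the second risk. It relies on equatorial delivery of the methyl group to the equatorial α‑bromoketone and on a clean double silylmethyl addition and Peterson elimination in one flask with a free bromohydrin present. The fallback sets out from 4 and builds the three‑carbon linker without silicon. Excess MeMgBr (3.5 equiv) gives (1S,2R,4R)‑2‑bromo‑4‑(2‑hydroxypropan‑2‑yl)‑1‑methylcyclohexan‑1‑ol F2. Burgess reagent dehydrates the unhindered side‑chain carbinol to (1S,2R,4R)‑2‑bromo‑1‑methyl‑4‑(prop‑1‑en‑2‑yl)cyclohexan‑1‑ol F3. Ene‑type chlorination with Ca(OCl)2 and CO2 gives (1S,2R,4R)‑2‑bromo‑4‑(3‑chloroprop‑1‑en‑2‑yl)‑1‑methylcyclohexan‑1‑ol F4. With NaI, F4 takes the place of 8 in the allylation of 13, so this fallback comes back to the route at 14.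

Step 8 is the third risk. A ketol dianion must be C‑alkylated by a hindered allylic bromide that carries a free tertiary alcohol, and proton transfer, O‑alkylation or α‑ketol rearrangement may compete. The fallback sets out from epoxy ketone 10 and moves the coupling ahead of the ketol construction, so that a simple mono‑enolate is used. Deprotonation of 10 with LiN(i‑Pr)2 and allylation with 8 gives (1S,3R,4S,6S)‑3‑{2‑[(1R,3R,4S)‑3‑bromo‑4‑hydroxy‑4‑methylcyclohexyl]prop‑2‑en‑1‑yl}‑1‑methyl‑4‑(prop‑1‑en‑2‑yl)‑7‑oxabicyclo[4.1.0]heptan‑2‑one F5. LiAlH4 in Et2O at −20 °C reduces the ketone and opens the epoxide at the secondary carbon while sparing the hindered secondary bromide, to give (1S,3R,4S)‑3‑{2‑[(1R,3R,4S)‑3‑bromo‑4‑hydroxy‑4‑methylcyclohexyl]prop‑2‑en‑1‑yl}‑1‑methyl‑4‑(prop‑1‑en‑2‑yl)cyclohexane‑1,2‑diol F6 as a mixture of C2 epimers. IBX oxidation of F6 comes back to the route at 14.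

**Further compounds**

F1 | step 2 | methyl (1R)‑4‑[(trimethylsilyl)oxy]cyclohex‑3‑ene‑1‑carboxylate | COC(=O)[C@@H]1CCC(O[Si](C)(C)C)=CC1
F2 | step 3 | (1S,2R,4R)‑2‑bromo‑4‑(2‑hydroxypropan‑2‑yl)‑1‑methylcyclohexan‑1‑ol | CC(C)(O)[C@@H]1CC[C@](C)(O)[C@H](Br)C1
F3 | step 3 | (1S,2R,4R)‑2‑bromo‑1‑methyl‑4‑(prop‑1‑en‑2‑yl)cyclohexan‑1‑ol | CC(=C)[C@@H]1CC[C@](C)(O)[C@H](Br)C1
F4 | step 3 | (1S,2R,4R)‑2‑bromo‑4‑(3‑chloroprop‑1‑en‑2‑yl)‑1‑methylcyclohexan‑1‑ol | C=C(CCl)[C@@H]1CC[C@](C)(O)[C@H](Br)C1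
F5 | step 8 | (1S,3R,4S,6S)‑3‑{2‑[(1R,3R,4S)‑3‑bromo‑4‑hydroxy‑4‑methylcyclohexyl]prop‑2‑en‑1‑yl}‑1‑methyl‑4‑(prop‑1‑en‑2‑yl)‑7‑oxabicyclo[4.1.0]heptan‑2‑one | C=C(C[C@@H]1[C@@H](C(=C)C)C[C@@H]2O[C@]2(C)C1=O)[C@@H]1CC[C@](C)(O)[C@H](Br)C1
F6 | step 8 | (1S,3R,4S)‑3‑{2‑[(1R,3R,4S)‑3‑bromo‑4‑hydroxy‑4‑methylcyclohexyl]prop‑2‑en‑1‑yl}‑1‑methyl‑4‑(prop‑1‑en‑2‑yl)cyclohexane‑1,2‑diol (C2 epimers) | C=C(C[C@@H]1[C@@H](C(=C)C)CC[C@](C)(O)C1O)[C@@H]1CC[C@](C)(O)[C@H](Br)C1
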